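# Design of a synthesis of 2,3,4,7-tetrabromo-1H-indole (8)

## The problem

Target 8 is a 1H-indole with bromine at C2 and C3 of the pyrrole ring and at C4 and C7 of the benzene ring, so that only C5–H, C6–H and N1–H remain. It has no stereocenter; the task is one of regiochemistry and of keeping four C–Br bonds intact. Electrophilic bromination of an indole takes C3, then C2, then C5 or C6, and never C4 together with C7, so the two benzo bromines must already sit para to each other in the arene from which the bicycle is built. An aniline already contains N1–C7a, which leaves the bridge N1–C2–C3 and its attachment to C3a to be constructed. The C–Br bonds exclude low-valent transition metals, halogen–metal exchange, dissolving metals and strongly negative cathode potentials. The 2,3-dibrominated N–H pyrrole ring is sensitive to acid, light and excess oxidant and should be made last. The feature that opens the plan is that C2 and C3 are neighbours that both end as C–Br: each can travel as a carboxyl carbon and be exchanged for bromine with loss of CO2, so the bridge can be the two central carbons of an acetylenedicarboxylate bound to nitrogen. In 2,5-dibromoaniline (1) one ortho position is blocked by bromine (future C7) and the other is a C–H (future C3a) next to the second bromine (future C4), so a dehydrogenative C3–C3a closure has only one place to go.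

## Retrosynthesis

**C2–Br and C3–Br (8 to 6, through 7).** Both pyrrole C–Br bonds are cut first and replaced by C–CO2H, which leads to 4,7-dibromo-1H-indole-2,3-dicarboxylic acid (6), with 3,4,7-tribromo-1H-indole-2-carboxylic acid (7) as the stage between. The neighbouring cut, to a C2/C3-unsubstituted indole followed by C–H bromination, would require both carboxyl groups to be removed first, and the C2 carboxyl of an indole leaves only on strong heating, usually with copper, a poor match for two aryl bromides. Ipso substitution makes the carboxyl group the leaving group, so one reagent at or below room temperature does both jobs. The forward reaction must deliver electrophilic bromine to C3 and C2 and none to C5, C6 or N1; the two benzo bromines deactivate the carbocycle enough for that.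

**Ester cleavage (6 to 5).** The diacid comes from dimethyl 4,7-dibromo-1H-indole-2,3-dicarboxylate (5). Methyl esters are preferred to tert-butyl or benzyl esters because they come from the cheapest acetylenedicarboxylate and are inert to the oxidative ring closure, where methanol as proton source can only exchange methyl for methyl. The forward reaction must reach the C3 ester, which lies peri to the C4 bromine, without displacing bromine.

**C3–C3a (5 to 3, through 4).** This is the central cut. It opens the pyrrole ring to dimethyl (Z)-2-[(2,5-dibromophenyl)amino]but-2-enedioate (3), which holds every heavy atom of 5 and two hydrogens more. Of the neighbouring cuts, N1–C7a would call for a metal-catalysed amination that has to distinguish several C–halogen bonds, and C2–C3 leaves no simple precursor. The dehydrogenative cut keeps the closure intramolecular, five-membered and regiochemically unambiguous. Forward, two electrons and two protons must be removed; an anode with iodide as mediator does this without a metal oxidant, passes through the 3H-indole 4, and releases H2 at the cathode. Two demands follow: a carbon radical flanked by an ester must attack an electron-poor ring at a position next to bromine, and the cathode must reduce protons and not C–Br. The first is met by intramolecularity and the absence of any other ortho C–H, the second by a protic co-solvent that keeps proton reduction at platinum always available.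

**N1–C2 (3 to 1 and 2).** The enamine is cut at nitrogen into 2,5-dibromoaniline (1) and dimethyl acetylenedicarboxylate (2), both commercial. Conjugate addition forms the bond in one step with no by-product and puts N1, C2, C3 and both future C–Br carbons in place. The aniline is weakly nucleophilic, so the forward reaction needs heat and a protic solvent. Its geometric outcome does not matter, because the C2=C3 geometry is lost at ring closure.

## Roads not taken

Alternative 1: benzene ring by cycloaddition. Here C3a–C4 and C7–C7a are cut. The electron-poor diene 2,5-dibromothiophene 1,1-dioxide A1 would add to the enamide tert-butyl 2,3-dihydro-1H-pyrrole-1-carboxylate A2 in an inverse-demand [4+2] cycloaddition, and loss of SO2 would give cis-fused, racemic tert-butyl 4,7-dibromo-2,3,3a,7a-tetrahydroindole-1-carboxylate A3 as the product of the key step. Its merits are that the diene termini fix bromine at C4 and C7 with certainty, that the electronic pairing is good, and that SO2 loss makes the step irreversible. Its weak points lie before and after. A1 is not commercial and must be made by S-oxidation of an electron-poor thiophene. A3 arrives four hydrogens above the indole level, so two dehydrogenations and removal of the carbamate are needed before 4,7-dibromo-1H-indole A4 is reached, and the two pyrrole bromines still have to be added. The brominated cyclohexadiene A3 can also lose HBr after double-bond migration during aromatization, which would cost a bromine. In fairness, the ring-forming step is a thermal pericyclic cascade and in that respect more predictable than an electrolysis untested on this substrate. The chosen plan sets against it that the 4,7-pattern is bought with compound 1, that no redox adjustment of the carbocycle is needed, and that four steps stand against six or seven.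

Alternative 2: aryne annulation. Here N1–C7a and C3–C3a are cut at once. Fluoride would act on 3,6-dibromo-2-(trimethylsilyl)phenyl trifluoromethanesulfonate A5 to release 3,6-dibromobenzyne A6 in the flask. The sulfonamide nitrogen of methyl N-tosylglycinate A7 would add, and the resulting aryl anion would attack the ester to give 4,7-dibromo-1-tosylindolin-3-one A8 as the product of the key step. Its merits are that two bonds form in one metal-free step and that the symmetric aryne A6 leaves no regiochemical question. Its weak points are three. A5 has to be made in several steps, with silicon placed between oxygen and bromine without halogen–metal exchange. After nitrogen adds, the aryl anion sits ortho to a C–Br bond and can expel bromide to form a new aryne in competition with ring closure. A8 has the wrong oxidation level at both pyrrole carbons: the ketone must be reduced and dehydrated and the sulfonyl group removed to reach A4 before two brominations. This road forms more bonds in its key step and needs no oxidant there. The chosen plan sets against it two commercial building blocks and pyrrole carbons that leave the key step ready for direct exchange to C–Br, at roughly half the length.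

Alternative 3: sigmatropic ortho-alkylation to an oxindole. Here C3–C3a, the same bond as in the chosen plan, is cut together with the N1–C2 amide bond. Aniline 1 would be N-chlorinated with a hypochlorite at low temperature and combined with ethyl 2-(methylthio)acetate A9 to an azasulfonium salt. An amine base would form the ylide, which rearranges by a [2,3]-sigmatropic shift onto the free ortho carbon, and acid would close the lactam to racemic 4,7-dibromo-3-(methylthio)indolin-2-one A10 as the product of the key step. Its merits are that the same aniline is used, that the rearrangement is intramolecular and can only reach the free ortho carbon, and that the method is well established for electron-poor and ortho-substituted anilines. The ring construction is more secure than in the chosen plan, and the overall length is about the same (four to five steps). Its weak points come afterwards. The sulfur must be removed, and 4,7-dibromoindolin-2-one A11 would have to be reached without the usual hydrogenolysis over activated Ni, which would also strip aryl bromine, so a chemoselective C–S reduction would have to be found. Deoxygenative bromination at C2 and bromination at C3 then follow, so the pyrrole carbons need three separate adjustments. The first step also needs cryogenic hypochlorite handling and a malodorous sulfide. The chosen plan carries the risk in its ring closure, this road in the step after it. The chosen plan sets against the better-known closure that both pyrrole carbons are exchanged for bromine by one reagent, that no reduction is run in the presence of C–Br bonds, and that H2 is the only stoichiometric by-product of ring formation.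

Key step: step 2

Assumption: the target is taken as the N-unsubstituted 1H-tautomer, and nitrogen stays unprotected throughout because the ring closure needs the N–H.

## Route

Step 1
Reactants: 1 2,5-dibromoaniline; 2 dimethyl acetylenedicarboxylate
Product: 3 dimethyl (Z)-2-[(2,5-dibromophenyl)amino]but-2-enedioate (N–H cis to the C3 ester across the double bond; the two esters trans)
Conditions: 2 (1.2 equiv), MeOH, 0 °C to reflux, 24 h
Reagents that add atoms: none
Why: Aza-Michael (conjugate) addition of the aniline nitrogen to the electron-poor alkyne, the standard entry to N-aryl aminobutenedioates, which also serves weakly nucleophilic ortho-halo anilines on heating; methanol protonates the intermediate allenolate, and the Z isomer should predominate because of its N–H···O=C hydrogen bond to the C3 ester, while any E isomer converges in step 2.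

Step 2
Reactants: 3 dimethyl (Z)-2-[(2,5-dibromophenyl)amino]but-2-enedioate
Product: 5 dimethyl 4,7-dibromo-1H-indole-2,3-dicarboxylate, via 3H-indole diester 4 (not isolated)
Conditions: undivided cell, graphite anode, Pt cathode, n-Bu4NI (0.5 equiv), LiClO4 (0.1 M), DMF/MeOH 9:1, constant current 10 mA, ca. 3 F per mol, 40 °C, N2
Reagents that add atoms: none
Why: Anodic oxidation of iodide gives iodine, which converts the enamine (deprotonated at N–H by cathodically formed methoxide) into an N–I or C3–I species; homolysis of that weak bond, or direct electron transfer from the enamine anion, gives a 1-azaallyl radical delocalized over N1 and the ester-bearing C3. Its carbon end adds to the only free ortho carbon of the N-aryl ring (C6 of the aniline, the future C3a) and forms the C3–C3a bond, closing the five-membered pyrrole ring by intramolecular homolytic aromatic substitution in a formally 5-endo-trig mode (the attacked C3a=C7a bond lies inside the new ring), as this reaction class does throughout. A second one-electron oxidation of the cyclohexadienyl radical and loss of the C3a proton give 3H-indole 4, whose C3–H shifts to nitrogen to give aromatic 5, while the cathode reduces methanol to H2. The closest known reaction type is the iodide-mediated anodic dehydrogenative annulation of N-aryl enamino esters and enaminones to indoles; the substrate here differs only in the second ester on C2. No stereocenter remains: C3 of 4 arises racemic and becomes trigonal in 5, and the Z or E geometry of 3 is lost in the delocalized radical. Site selectivity is secured by the substrate, since the other ortho position carries bromine. Chemoselectivity is secured at the cathode by the protic co-solvent, because protons are reduced at platinum at a much less negative potential than an aryl C–Br bond or the push-pull alkene, and at the anode by the mediator, which holds the potential at the iodide/iodine couple, far below that needed to oxidize a bromoarene. Methanol can only exchange methyl for methyl at the esters.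

Step 3
Reactants: 5 dimethyl 4,7-dibromo-1H-indole-2,3-dicarboxylate
Product: 6 4,7-dibromo-1H-indole-2,3-dicarboxylic acid
Conditions: NaOH (6 equiv), MeOH/H2O 2:1, reflux; then 2 M HCl, 0 °C, to pH 2
Reagents that add atoms: sodium hydroxide, [Na+].[OH-]
Why: Saponification of both methyl esters by acyl–oxygen cleavage, the usual way from indole-2,3-dicarboxylates to the diacids; the aryl bromides are not activated toward hydroxide, and cold acidification should precipitate the diacid before the C3 carboxyl can be lost.

Step 4
Reactants: 6 4,7-dibromo-1H-indole-2,3-dicarboxylic acid
Product: 8 2,3,4,7-tetrabromo-1H-indole, via 3,4,7-tribromo-1H-indole-2-carboxylic acid 7 (not isolated)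
Conditions: NBS (2.2 equiv), LiOAc (10 mol %), DMF, 0 °C to rt, dark; aq. Na2S2O3 work-up
Reagents that add atoms: N-bromosuccinimide, O=C1CCC(=O)N1Br
Why: Double ipso-bromodecarboxylation (halodecarboxylation of heteroaromatic acids, known for indole-2-carboxylic and indole-2,3-dicarboxylic acids): electrophilic bromine attacks C3, the most nucleophilic indole carbon, and the 3-bromo-3H-indolium carboxylate loses CO2 to give 7; a second equivalent attacks C3 again and bromine shifts to C2 (or attacks C2 directly) with loss of the second CO2. The benzene ring, deactivated by two bromines, should stay untouched.

## Compound list

1 | 2,5-dibromoaniline | Nc1cc(Br)ccc1Br | starting material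
2 | dimethyl acetylenedicarboxylate (dimethyl but-2-ynedioate) | COC(=O)C#CC(=O)OC | starting material
3 | dimethyl (Z)-2-[(2,5-dibromophenyl)amino]but-2-enedioate | COC(=O)/C=C(\Nc1cc(Br)ccc1Br)C(=O)OC | intermediate
4 | dimethyl 4,7-dibromo-3H-indole-2,3-dicarboxylate (racemic, formed in the flask) | COC(=O)C1=Nc2c(Br)ccc(Br)c2C1C(=O)OC | intermediate
5 | dimethyl 4,7-dibromo-1H-indole-2,3-dicarboxylate | COC(=O)c1[nH]c2c(Br)ccc(Br)c2c1C(=O)OC | intermediate
6 | 4,7-dibromo-1H-indole-2,3-dicarboxylic acid | OC(=O)c1[nH]c2c(Br)ccc(Br)c2c1C(=O)O | intermediate
7 | 3,4,7-tribromo-1H-indole-2-carboxylic acid (formed in the flask) | OC(=O)c1[nH]c2c(Br)ccc(Br)c2c1Br | intermediate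
8 | 2,3,4,7-tetrabromo-1H-indole | Brc1[nH]c2c(Br)ccc(Br)c2c1Br | target

## Step count and points of risk

Total step count: 4. Longest linear sequence: 4 steps (1 to 3 to 5 to 6 to 8).

The key step, step 2, is the least certain. The most likely failure is that ring closure does not keep pace with iodination, so that the enamine is only iodinated at C3 or couples intermolecularly. The reason is that the carbon radical is electrophilic (flanked by an ester and an imine) and must attack, in an endo mode, a ring deactivated by two bromines at a position next to one of them. Less likely are cathodic loss of bromine if the proton supply runs short, and ipso attack at the brominated ortho carbon with expulsion of bromine. The fallback sets out from 3 and returns at 5 by a palladium-catalysed aerobic C–H/C–H cyclization: Pd(OAc)2 (10 mol %), O2 (1 atm), DMA/PivOH, 120 °C. Divalent palladium binds the enamine carbon, palladates the ortho C–H by concerted metalation–deprotonation (helped by the adjacent bromine, which acidifies that C–H), and reductive elimination forms C3–C3a. O2 returns zerovalent palladium to the divalent state. This oxidative cyclization is known for adducts of anilines with acetylenedicarboxylates. Its cost is that the C–Br bonds meet transient zerovalent palladium, which the absence of phosphine and the oxidizing atmosphere should limit. The detour makes no new compound (entry F0).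

Step 4 comes next. The most likely failure is stalling after the first substitution, so that bromodecarboxylation at C2 stays incomplete, or over-oxidation of the N–H pyrrole ring by surplus electrophilic bromine (N-bromination, oxygenation at C2). The reason is that C2 is not the intrinsically nucleophilic carbon and the second CO2 has to leave after a bromine shift. The fallback sets out from 6 and replaces ipso substitution by decarboxylation followed by C–H bromination. Silver-catalysed protodecarboxylation (Ag2CO3 10 mol %, AcOH, DMSO, 120 °C) should remove both carboxyl groups without touching C–Br and give 4,7-dibromo-1H-indole F1. NBS (2.05 equiv) in DMF at 0 °C then brominates C3 to give 3,4,7-tribromo-1H-indole F2, which is not isolated, and then C2. The sequence rejoins the route at 8.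

Step 3 is the third risk. The most likely failure is incomplete hydrolysis at C3: that ester is shielded by the peri bromine at C4 and, once hydroxide has deprotonated N1, belongs to a vinylogous carbamate anion that is a poor electrophile. Forcing the conditions invites loss of CO2 from C3 on acidification. The fallback sets out from 5 and switches from acyl–oxygen to alkyl–oxygen cleavage: BBr3 (4 equiv), CH2Cl2, 0 °C to rt, then water. Boron coordinates the carbonyl oxygen and bromide attacks the methyl carbon, so hindrance at the carbonyl no longer matters and no N-anion is formed. Aqueous work-up releases 6, where the route is rejoined. No new compound is made (entry F0).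

## Further compounds

F0 | step 2 | none | none
F1 | step 4 | 4,7-dibromo-1H-indole | Brc1ccc(Br)c2[nH]ccc12
F2 | step 4 | 3,4,7-tribromo-1H-indole | Brc1c[nH]c2c(Br)ccc(Br)c12
F0 | step 3 | none | none
A1 | alternative 1 | 2,5-dibromothiophene 1,1-dioxide | O=S1(=O)C(Br)=CC=C1Br
A2 | alternative 1 | tert-butyl 2,3-dihydro-1H-pyrrole-1-carboxylate | CC(C)(C)OC(=O)N1CCC=C1
A3 | alternative 1 | tert-butyl cis-4,7-dibromo-2,3,3a,7a-tetrahydroindole-1-carboxylate (racemic, one enantiomer drawn) | CC(C)(C)OC(=O)N1CC[C@@H]2C(Br)=CC=C(Br)[C@H]12
A4 | alternative 1 | 4,7-dibromo-1H-indole | Brc1ccc(Br)c2[nH]ccc12
A5 | alternative 2 | 3,6-dibromo-2-(trimethylsilyl)phenyl trifluoromethanesulfonate | C[Si](C)(C)c1c(Br)ccc(Br)c1OS(=O)(=O)C(F)(F)F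
A6 | alternative 2 | 3,6-dibromobenzyne | BrC1=CC=C(Br)C#C1
A7 | alternative 2 | methyl N-tosylglycinate | COC(=O)CNS(=O)(=O)c1ccc(C)cc1
A8 | alternative 2 | 4,7-dibromo-1-tosylindolin-3-one | Cc1ccc(cc1)S(=O)(=O)N1CC(=O)c2c(Br)ccc(Br)c21
A9 | alternative 3 | ethyl 2-(methylthio)acetate | CCOC(=O)CSC
A10 | alternative 3 | 4,7-dibromo-3-(methylthio)indolin-2-one (racemic) | CSC1C(=O)Nc2c(Br)ccc(Br)c12
A11 | alternative 3 | 4,7-dibromoindolin-2-one | O=C1Cc2c(Br)ccc(Br)c2N1
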